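Retrosynthetic cuts, in order: O18–acetyl; C13=C16 and C14=C15 (back to a C13≡C14 alkyne plus ethylene); C7–H and C8–O (through the 7,8-epoxide to a C7=C8 alkene); C7=C8 (ring B, metathesis); C6–C7; C9–C10; C10–C20; C5–C6; C4–C19.
Enabling feature: in ring B, O6 and O8 are cis-1,3 and both equatorial. C7–C8 lies between two arms (C5–C6 and C10–C9) that are trans-diequatorial on ring A. A C7=C8 alkene beside the C6 carbinol therefore closes ring B easily and accepts O8 from the O6 face.
Forward order: ring A is a Birch-derived cyclohexenone, substituted in turn at C4, C5 and C10. C9 and the capped side chain arrive together in one Claisen step. Ring B then closes by metathesis, and the 1,3-diene is released from the alkyne in the last step.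
Stereochemistry: C4 comes from a chiral copper catalyst and C5 from attack anti to the C18 arm. C10 and C9 are set together by a chair Claisen transition state anti to the C5 substituent. C6 comes from CBS reduction of an acyclic vinyl ketone, and C8 from O6-directed epoxidation, kept in the hydride opening at C7.

Key step: step 16

Remark: labdane numbering (C1–C20) is used for all intermediates.
Assumption: the (S,S)-phosphoramidite of step 3 is taken to deliver methyl to the enone face that gives 4S, by analogy with other 3-alkylcyclohexenones. Its antipode is equally available.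

Step 1
Reactants: 1 3-methoxybenzyl alcohol
Product: 3 3-(hydroxymethyl)cyclohex-2-en-1-one, via dihydroanisole 2 (not isolated)
Conditions: Li, NH3(l), t-BuOH, THF, −78 to −33 °C; then 2 M HCl, THF, rt
Reagents that add atoms: water, O
Why: Birch reduction leaves the two donor-bearing carbons sp2 (the benzylic C–O bond is protected as its alkoxide), and acid hydrolysis of the enol ether with migration of the alkene into conjugation should give the 3-substituted enone.

Step 2
Reactants: 3 3-(hydroxymethyl)cyclohex-2-en-1-one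
Product: 4 3-{[(tert-butyldiphenylsilyl)oxy]methyl}cyclohex-2-en-1-one
Conditions: t-BuPh2SiCl, imidazole, CH2Cl2, rt
Reagents that add atoms: tert-butyl(chloro)diphenylsilane, CC(C)(C)[Si](Cl)(c1ccccc1)c1ccccc1
Why: Routine silylation of a primary alcohol, with the bulky silyl group chosen to survive the later acid, base and hydride steps and to make the C18 arm far larger than the C19 methyl group.

Step 3
Reactants: 4 3-{[(tert-butyldiphenylsilyl)oxy]methyl}cyclohex-2-en-1-one
Product: 6 tert-butyl{[(1S)-1-methyl-3-(trimethylsilyloxy)cyclohex-2-en-1-yl]methoxy}diphenylsilane, via aluminium enolate 5 (not isolated)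
Conditions: Me3Al, Cu(O2CC4H3S) (2 mol %), (S,S)-N,N-bis(1-phenylethyl)dibenzo[d,f][1,3,2]dioxaphosphepin-6-amine (4 mol %), Et2O, −30 °C; then Me3SiOTf, −30 to 0 °C
Reagents that add atoms: trimethylaluminium, C[Al](C)C; trimethylsilyl triflate, C[Si](C)(C)OS(=O)(=O)C(F)(F)F
Why: Copper-catalysed asymmetric conjugate addition of Me3Al to a 3-substituted cyclohexenone builds the C4 quaternary centre under ligand control, and silylation of the aluminium enolate fixes the enolate regiochemistry at C5=C10.

Step 4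
Reactants: 6 tert-butyl{[(1S)-1-methyl-3-(trimethylsilyloxy)cyclohex-2-en-1-yl]methoxy}diphenylsilane
Product: 7 (2R,3S)-3-{[(tert-butyldiphenylsilyl)oxy]methyl}-2-(1,3-dithian-2-yl)-3-methylcyclohexan-1-one
Conditions: 1,3-dithiane, Ph3CBF4, CH2Cl2, 40 °C; then 6, CH2Cl2–MeNO2, −78 °C
Reagents that add atoms: 1,3-dithiane (used as its 2-ylium tetrafluoroborate), C1CSCSC1
Why: Mukaiyama-type alkylation of the silyl enol ether with the 1,3-dithian-2-ylium cation puts a masked formyl carbon (C6) on C5, and axial attack on the half-chair that holds CH2OSi pseudo-axial brings the bulky cation in anti to that arm, so C6 should end up trans to C18.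

Step 5
Reactants: 7 (2R,3S)-3-{[(tert-butyldiphenylsilyl)oxy]methyl}-2-(1,3-dithian-2-yl)-3-methylcyclohexan-1-one
Product: 8 tert-butyl{[(1S,2R,3E)-2-(1,3-dithian-2-yl)-3-(methoxymethylidene)-1-methylcyclohexyl]methoxy}diphenylsilane
Conditions: MeOCH2PPh3Cl, KN(SiMe3)2, THF, 0 °C; then 7, 0 °C to rt
Reagents that add atoms: (methoxymethyl)triphenylphosphonium chloride, [Cl-].COC[P+](c1ccccc1)(c1ccccc1)c1ccccc1
Why: Wittig alkoxymethylenation adds C20 to the C10 ketone, and the E/Z ratio of the enol ether does not matter because the geometry is equilibrated in step 9 (the E isomer is drawn).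

Step 6
Reactants: 9 5-(trimethylsilyl)pent-4-yn-1-ol
Product: 10 5-(trimethylsilyl)pent-4-ynal
Conditions: Dess–Martin periodinane, CH2Cl2, rt
Reagents that add atoms: none
Why: Dess–Martin oxidation stops cleanly at the aldehyde and leaves the alkynylsilane untouched.

Step 7
Reactants: 10 5-(trimethylsilyl)pent-4-ynal
Product: 11 ethyl (2E)-2-methyl-7-(trimethylsilyl)hept-2-en-6-ynoate
Conditions: Ph3P=C(Me)CO2Et, CH2Cl2, rt
Reagents that add atoms: ethyl 2-(triphenylphosphoranylidene)propanoate, CCOC(=O)C(C)=P(c1ccccc1)(c1ccccc1)c1ccccc1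
Why: Wittig olefination with a stabilised α-methyl ylide should give the E trisubstituted enoate, which carries C8, C9, C11–C14 and C17.

Step 8
Reactants: 11 ethyl (2E)-2-methyl-7-(trimethylsilyl)hept-2-en-6-ynoate
Product: 12 (2E)-2-methyl-7-(trimethylsilyl)hept-2-en-6-yn-1-ol
Conditions: iBu2AlH (2.2 equiv), CH2Cl2, −78 °C
Reagents that add atoms: none
Why: 1,2-Reduction of an enoate with iBu2AlH gives the allylic alcohol with the E geometry retained.

Step 9
Reactants: 8 tert-butyl{[(1S,2R,3E)-2-(1,3-dithian-2-yl)-3-(methoxymethylidene)-1-methylcyclohexyl]methoxy}diphenylsilane; 12 (2E)-2-methyl-7-(trimethylsilyl)hept-2-en-6-yn-1-ol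
Product: 14 (1R,2R,3S)-3-{[(tert-butyldiphenylsilyl)oxy]methyl}-2-(1,3-dithian-2-yl)-3-methyl-1-[(3R)-2-methyl-7-(trimethylsilyl)hept-1-en-6-yn-3-yl]cyclohexane-1-carbaldehyde, via allyl enol ether 13 (not isolated)
Conditions: 12 (2 equiv), EtCO2H (10 mol %), o-xylene, 4 Å sieves, 145 °C
Reagents that add atoms: none
Why: Weak acid exchanges OMe for the allylic alkoxy group through the mixed acetal and keeps the enol ether geometry in equilibrium (C10 is the only α-carbon, so regiochemistry is unambiguous), so the aliphatic Claisen rearrangement should run through the less crowded E enol ether in a chair transition state on the ring face opposite the C5 dithianyl group and the axial C19 methyl, which places C9 equatorial and the formyl carbon C20 axial on C10 and, with the E allylic alkene, gives the required C9 configuration together with the isopropenyl group.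

Step 10
Reactants: 14 (1R,2R,3S)-3-{[(tert-butyldiphenylsilyl)oxy]methyl}-2-(1,3-dithian-2-yl)-3-methyl-1-[(3R)-2-methyl-7-(trimethylsilyl)hept-1-en-6-yn-3-yl]cyclohexane-1-carbaldehyde
Product: 15 tosylhydrazone of aldehyde 14
Conditions: TsNHNH2, THF, 50 °C
Reagents that add atoms: 4-methylbenzenesulfonohydrazide, Cc1ccc(cc1)S(=O)(=O)NN
Why: Condensation of an aldehyde with tosylhydrazide proceeds even at a neopentyl formyl group and touches no stereocentre.

Step 11
Reactants: 15 tosylhydrazone of aldehyde 14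
Product: 17 tert-butyl({(1S,2S,3S)-2-(1,3-dithian-2-yl)-1,3-dimethyl-3-[(3R)-2-methyl-7-(trimethylsilyl)hept-1-en-6-yn-3-yl]cyclohexyl}methoxy)diphenylsilane, via alkyl diazene 16 (not isolated)
Conditions: catecholborane, CHCl3, 0 °C; then NaOAc·3H2O, 60 °C
Reagents that add atoms: none
Why: Caglioti-type tosylhydrazone deoxygenation (hydroboration of C=N, acetate-induced loss of sulfinate, loss of N2 from the diazene) turns the formyl group into the C20 methyl, and it is run before the C6 vinyl group exists so that no alkene stands in a 5-hexenyl relation to C20.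

Step 12
Reactants: 17 tert-butyl({(1S,2S,3S)-2-(1,3-dithian-2-yl)-1,3-dimethyl-3-[(3R)-2-methyl-7-(trimethylsilyl)hept-1-en-6-yn-3-yl]cyclohexyl}methoxy)diphenylsilane
Product: 18 (1S,2S,6S)-2-{[(tert-butyldiphenylsilyl)oxy]methyl}-2,6-dimethyl-6-[(3R)-2-methyl-7-(trimethylsilyl)hept-1-en-6-yn-3-yl]cyclohexane-1-carbaldehyde
Conditions: MeI, CaCO3, MeCN–H2O 9:1, 45 °C
Reagents that add atoms: water, O
Why: S-Methylation and hydrolysis of the dithiane frees the C6 aldehyde under near-neutral conditions that should neither enolise C5 nor affect the alkene, the alkynylsilane or the silyl ether.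

Step 13
Reactants: 18 (1S,2S,6S)-2-{[(tert-butyldiphenylsilyl)oxy]methyl}-2,6-dimethyl-6-[(3R)-2-methyl-7-(trimethylsilyl)hept-1-en-6-yn-3-yl]cyclohexane-1-carbaldehyde
Product: 19 allylic alcohol from vinyl addition to 18 (both C6 epimers)
Conditions: CH2=CHMgBr, THF, −78 to 0 °C
Reagents that add atoms: vinylmagnesium bromide, C=C[Mg]Br
Why: Grignard 1,2-addition of the small vinyl nucleophile forms C6–C7, and the C6 configuration is left uncontrolled because it is erased in the next step.

Step 14
Reactants: 19 allylic alcohol from vinyl addition to 18 (both C6 epimers)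
Product: 20 1-[(1S,2S,6S)-2-{[(tert-butyldiphenylsilyl)oxy]methyl}-2,6-dimethyl-6-[(3R)-2-methyl-7-(trimethylsilyl)hept-1-en-6-yn-3-yl]cyclohexyl]prop-2-en-1-one
Conditions: Dess–Martin periodinane, CH2Cl2, 0 °C to rt
Reagents that add atoms: none
Why: Dess–Martin oxidation converts both epimers into one vinyl ketone under neutral conditions that should leave the hindered C5–H untouched.

Step 15
Reactants: 20 1-[(1S,2S,6S)-2-{[(tert-butyldiphenylsilyl)oxy]methyl}-2,6-dimethyl-6-[(3R)-2-methyl-7-(trimethylsilyl)hept-1-en-6-yn-3-yl]cyclohexyl]prop-2-en-1-one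
Product: 21 (1R)-1-[(1S,2S,6S)-2-{[(tert-butyldiphenylsilyl)oxy]methyl}-2,6-dimethyl-6-[(3R)-2-methyl-7-(trimethylsilyl)hept-1-en-6-yn-3-yl]cyclohexyl]prop-2-en-1-ol
Conditions: (S)-2-methyl-CBS-oxazaborolidine, catecholborane, toluene, −78 °C
Reagents that add atoms: none
Why: In the Corey–Bakshi–Shibata reduction the ring A residue flanked by two quaternary carbons acts as the large group and vinyl as the small one, so the (S)-catalyst should deliver hydride to the face that gives 6R, while catecholborane at low temperature spares the alkenes and the alkyne.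

Step 16
Reactants: 21 (1R)-1-[(1S,2S,6S)-2-{[(tert-butyldiphenylsilyl)oxy]methyl}-2,6-dimethyl-6-[(3R)-2-methyl-7-(trimethylsilyl)hept-1-en-6-yn-3-yl]cyclohexyl]prop-2-en-1-ol
Product: 22 (4S,5S,6R,9R,10S)-18-(tert-butyldiphenylsilyloxy)-14-(trimethylsilyl)-15,16-dinorlabd-7-en-13-yn-6-ol
Conditions: second-generation Grubbs catalyst RuCl2(=CHPh)(PCy3)(H2IMes) (5 mol %), 1,4-benzoquinone (10 mol %), toluene (2 mM), 80 °C, argon sparge
Reagents that add atoms: none
Why: The ruthenium benzylidene exchanges first with the monosubstituted C6 vinyl group, the resulting C7 alkylidene adds across the C8=CH2 bond of the isopropenyl group to give a ruthenacyclobutane, and cycloreversion releases the C7=C8 alkene and Ru=CH2, which leaves as ethylene on the next turnover. The closest known reaction type is ring-closing diene metathesis to a trisubstituted cyclohexene next to a free allylic alcohol. Ring B closes as a six-membered carbocycle from two arms that sit trans-diequatorial (gauche) on C5 and C10 of the ring A chair, so the reacting ends are held close and the trans-decalin forms without added strain. No stereocentre is created, and C5, C6, C9 and C10 are spectators. The step needs initiation at the vinyl group only, closure rather than dimerisation, an inert alkyne, and no isomerisation of the allylic alcohol to a ketone. These are secured by the hindrance of the 1,1-disubstituted alkene, high dilution with removal of ethylene, the Me3Si cap on the alkyne, and benzoquinone as a scavenger of ruthenium hydrides.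

Step 17
Reactants: 22 (4S,5S,6R,9R,10S)-18-(tert-butyldiphenylsilyloxy)-14-(trimethylsilyl)-15,16-dinorlabd-7-en-13-yn-6-ol
Product: 23 (4S,5S,6S,7S,8R,9S,10R)-18-(tert-butyldiphenylsilyloxy)-7,8-epoxy-14-(trimethylsilyl)-15,16-dinorlabd-13-yn-6-ol
Conditions: mCPBA, CH2Cl2, 0 °C
Reagents that add atoms: 3-chloroperbenzoic acid, OOC(=O)c1cccc(Cl)c1
Why: In this Henbest hydroxyl-directed epoxidation the pseudo-equatorial C6 hydroxyl, which suits peracid hydrogen bonding better than metal-alkoxide delivery, guides the oxidant to its own face while the axial C20 methyl blocks the other face, so the C8 oxygen should enter cis to O6, and C7=C8 is the only alkene present.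

Step 18
Reactants: 23 (4S,5S,6S,7S,8R,9S,10R)-18-(tert-butyldiphenylsilyloxy)-7,8-epoxy-14-(trimethylsilyl)-15,16-dinorlabd-13-yn-6-ol
Product: 24 (4S,5S,6R,8S,9S,10R)-18-(tert-butyldiphenylsilyloxy)-14-(trimethylsilyl)-15,16-dinorlabd-13-yne-6,8-diol
Conditions: LiAlH4, THF, 65 °C
Reagents that add atoms: none
Why: Aluminium hydride opening of a 2,3-epoxy alcohol to the 1,3-diol should occur by SN2 attack at the secondary C7, because C8 is fully substituted and shielded by the axial C20 methyl, so the C8–O bond is never broken and O8 stays equatorial and cis to O6 with C17 axial.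

Step 19
Reactants: 24 (4S,5S,6R,8S,9S,10R)-18-(tert-butyldiphenylsilyloxy)-14-(trimethylsilyl)-15,16-dinorlabd-13-yne-6,8-diol
Product: 25 (4S,5S,6R,8S,9S,10R)-15,16-dinorlabd-13-yne-6,8,18-triol
Conditions: Bu4NF, THF, rt
Reagents that add atoms: none
Why: Fluoride-induced desilylation cleaves the O–Si bond at C18 and the C(sp)–Si bond at C14 in one operation.

Step 20
Reactants: 25 (4S,5S,6R,8S,9S,10R)-15,16-dinorlabd-13-yne-6,8,18-triol
Product: 26 (4S,5S,6R,8S,9S,10R)-6,8-dihydroxy-15,16-dinorlabd-13-yn-18-yl acetate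
Conditions: AcCl (1.05 equiv), 2,4,6-collidine, CH2Cl2, −78 °C
Reagents that add atoms: acetyl chloride, CC(=O)Cl
Why: Chemoselective acylation should pick the only primary hydroxyl (C18) over the hindered secondary C6 and the tertiary C8 hydroxyls.

Step 21
Reactants: 26 (4S,5S,6R,8S,9S,10R)-6,8-dihydroxy-15,16-dinorlabd-13-yn-18-yl acetate
Product: 27 (4S,5S,6R,8S,9S,10R)-6,8-dihydroxylabda-13(16),14-dien-18-yl acetate
Conditions: ethylene (1 atm), second-generation Grubbs catalyst RuCl2(=CHPh)(PCy3)(H2IMes) (5 mol %), CH2Cl2, rt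
Reagents that add atoms: ethylene, C=C
Why: Enyne cross-metathesis of a terminal alkyne with ethylene gives the 2-substituted buta-1,3-diene directly (ethylene supplies C15 and C16), tolerates the free hydroxyls and the acetate, and keeps the sensitive diene out of every earlier step.

Compound list
1 | 3-methoxybenzyl alcohol | COc1cccc(CO)c1 | starting material
2 | (5-methoxycyclohexa-1,4-dien-1-yl)methanol | COC1=CCC=C(CO)C1 | intermediate
3 | 3-(hydroxymethyl)cyclohex-2-en-1-one | O=C1C=C(CO)CCC1 | intermediate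
4 | 3-{[(tert-butyldiphenylsilyl)oxy]methyl}cyclohex-2-en-1-one | O=C1C=C(CO[Si](c2ccccc2)(c2ccccc2)C(C)(C)C)CCC1 | intermediate
5 | dimethylaluminium C5=C10 enolate, 4S | C[Al](C)OC1=C[C@@](C)(CO[Si](c2ccccc2)(c2ccccc2)C(C)(C)C)CCC1 | intermediate
6 | tert-butyl{[(1S)-1-methyl-3-(trimethylsilyloxy)cyclohex-2-en-1-yl]methoxy}diphenylsilane | C[Si](C)(C)OC1=C[C@@](C)(CO[Si](c2ccccc2)(c2ccccc2)C(C)(C)C)CCC1 | intermediate
7 | (2R,3S)-3-{[(tert-butyldiphenylsilyl)oxy]methyl}-2-(1,3-dithian-2-yl)-3-methylcyclohexan-1-one | O=C1CCC[C@](C)(CO[Si](c2ccccc2)(c2ccccc2)C(C)(C)C)[C@H]1C1SCCCS1 | intermediate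
8 | tert-butyl{[(1S,2R,3E)-2-(1,3-dithian-2-yl)-3-(methoxymethylidene)-1-methylcyclohexyl]methoxy}diphenylsilane | CO/C=C1\CCC[C@](C)(CO[Si](c2ccccc2)(c2ccccc2)C(C)(C)C)[C@H]1C1SCCCS1 | intermediate
9 | 5-(trimethylsilyl)pent-4-yn-1-ol | C[Si](C)(C)C#CCCCO | starting material
10 | 5-(trimethylsilyl)pent-4-ynal | C[Si](C)(C)C#CCCC=O | intermediate
11 | ethyl (2E)-2-methyl-7-(trimethylsilyl)hept-2-en-6-ynoate | CCOC(=O)/C(C)=C/CCC#C[Si](C)(C)C | intermediate
12 | (2E)-2-methyl-7-(trimethylsilyl)hept-2-en-6-yn-1-ol | OC/C(C)=C/CCC#C[Si](C)(C)C | intermediate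
13 | E enol ether of C20 with the (2E)-2-methyl-7-(trimethylsilyl)hept-2-en-6-ynyl group on oxygen (4S,5R) | C[Si](C)(C)C#CCC/C=C(\C)CO/C=C1\CCC[C@](C)(CO[Si](c2ccccc2)(c2ccccc2)C(C)(C)C)[C@H]1C1SCCCS1 | intermediate
14 | (1R,2R,3S)-3-{[(tert-butyldiphenylsilyl)oxy]methyl}-2-(1,3-dithian-2-yl)-3-methyl-1-[(3R)-2-methyl-7-(trimethylsilyl)hept-1-en-6-yn-3-yl]cyclohexane-1-carbaldehyde | C[Si](C)(C)C#CCC[C@H](C(C)=C)[C@]1(C=O)CCC[C@](C)(CO[Si](c2ccccc2)(c2ccccc2)C(C)(C)C)[C@H]1C1SCCCS1 | intermediate
15 | tosylhydrazone of aldehyde 14 | C[Si](C)(C)C#CCC[C@H](C(C)=C)[C@]1(/C=N/NS(=O)(=O)c2ccc(C)cc2)CCC[C@](C)(CO[Si](c2ccccc2)(c2ccccc2)C(C)(C)C)[C@H]1C1SCCCS1 | intermediate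
16 | C20 monoalkyl diazene | C[Si](C)(C)C#CCC[C@H](C(C)=C)[C@]1(CN=N)CCC[C@](C)(CO[Si](c2ccccc2)(c2ccccc2)C(C)(C)C)[C@H]1C1SCCCS1 | intermediate
17 | tert-butyl({(1S,2S,3S)-2-(1,3-dithian-2-yl)-1,3-dimethyl-3-[(3R)-2-methyl-7-(trimethylsilyl)hept-1-en-6-yn-3-yl]cyclohexyl}methoxy)diphenylsilane | C[Si](C)(C)C#CCC[C@H](C(C)=C)[C@]1(C)CCC[C@](C)(CO[Si](c2ccccc2)(c2ccccc2)C(C)(C)C)[C@H]1C1SCCCS1 | intermediate
18 | (1S,2S,6S)-2-{[(tert-butyldiphenylsilyl)oxy]methyl}-2,6-dimethyl-6-[(3R)-2-methyl-7-(trimethylsilyl)hept-1-en-6-yn-3-yl]cyclohexane-1-carbaldehyde | C[Si](C)(C)C#CCC[C@H](C(C)=C)[C@]1(C)CCC[C@](C)(CO[Si](c2ccccc2)(c2ccccc2)C(C)(C)C)[C@H]1C=O | intermediate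
19 | vinyl carbinol from 18, mixture of C6 epimers (C6 left undefined) | C[Si](C)(C)C#CCC[C@H](C(C)=C)[C@]1(C)CCC[C@](C)(CO[Si](c2ccccc2)(c2ccccc2)C(C)(C)C)[C@H]1C(O)C=C | intermediate
20 | 1-[(1S,2S,6S)-2-{[(tert-butyldiphenylsilyl)oxy]methyl}-2,6-dimethyl-6-[(3R)-2-methyl-7-(trimethylsilyl)hept-1-en-6-yn-3-yl]cyclohexyl]prop-2-en-1-one | C[Si](C)(C)C#CCC[C@H](C(C)=C)[C@]1(C)CCC[C@](C)(CO[Si](c2ccccc2)(c2ccccc2)C(C)(C)C)[C@H]1C(=O)C=C | intermediate
21 | (1R)-1-[(1S,2S,6S)-2-{[(tert-butyldiphenylsilyl)oxy]methyl}-2,6-dimethyl-6-[(3R)-2-methyl-7-(trimethylsilyl)hept-1-en-6-yn-3-yl]cyclohexyl]prop-2-en-1-ol (metathesis precursor) | C[Si](C)(C)C#CCC[C@H](C(C)=C)[C@]1(C)CCC[C@](C)(CO[Si](c2ccccc2)(c2ccccc2)C(C)(C)C)[C@H]1[C@H](O)C=C | intermediate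
22 | (4S,5S,6R,9R,10S)-18-(tert-butyldiphenylsilyloxy)-14-(trimethylsilyl)-15,16-dinorlabd-7-en-13-yn-6-ol (metathesis product) | C[Si](C)(C)C#CCC[C@H]1[C@]2(C)CCC[C@](C)(CO[Si](c3ccccc3)(c3ccccc3)C(C)(C)C)[C@H]2[C@H](O)C=C1C | intermediate
23 | (4S,5S,6S,7S,8R,9S,10R)-18-(tert-butyldiphenylsilyloxy)-7,8-epoxy-14-(trimethylsilyl)-15,16-dinorlabd-13-yn-6-ol | C[Si](C)(C)C#CCC[C@H]1[C@]2(C)CCC[C@](C)(CO[Si](c4ccccc4)(c4ccccc4)C(C)(C)C)[C@H]2[C@H](O)[C@@H]3O[C@]13C | intermediate
24 | (4S,5S,6R,8S,9S,10R)-18-(tert-butyldiphenylsilyloxy)-14-(trimethylsilyl)-15,16-dinorlabd-13-yne-6,8-diol | C[Si](C)(C)C#CCC[C@H]1[C@]2(C)CCC[C@](C)(CO[Si](c3ccccc3)(c3ccccc3)C(C)(C)C)[C@H]2[C@H](O)C[C@]1(C)O | intermediate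
25 | (4S,5S,6R,8S,9S,10R)-15,16-dinorlabd-13-yne-6,8,18-triol | C#CCC[C@H]1[C@]2(C)CCC[C@](C)(CO)[C@H]2[C@H](O)C[C@]1(C)O | intermediate
26 | (4S,5S,6R,8S,9S,10R)-6,8-dihydroxy-15,16-dinorlabd-13-yn-18-yl acetate | C#CCC[C@H]1[C@]2(C)CCC[C@](C)(COC(C)=O)[C@H]2[C@H](O)C[C@]1(C)O | intermediate
27 | (4S,5S,6R,8S,9S,10R)-6,8-dihydroxylabda-13(16),14-dien-18-yl acetate | C=CC(=C)CC[C@H]1[C@]2(C)CCC[C@](C)(COC(C)=O)[C@H]2[C@H](O)C[C@]1(C)O | target

Total step count: 21. Longest linear sequence: 18 steps (steps 1–5 and 9–21). Steps 6–8 form the side branch.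

Steps most likely to fail

Step 9 (enol ether exchange and Claisen rearrangement). The weak acid may ionise the allylic alcohol faster than exchange occurs. The crowding around C10 may slow the rearrangement or let a boat transition state erode the selectivity at C9. The fallback makes the allyl enol ether by olefination instead of exchange and sets out from 12 and 7. Alcohol 12 is treated with paraformaldehyde and Me3SiCl to give the chloromethyl ether F1, and PPh3 converts this into the phosphonium chloride F2. The ylide of F2, formed with KN(SiMe3)2, is condensed with ketone 7 to give 13 under basic conditions. The geometric isomers of 13 are separated on base-washed silica. Only the E isomer is heated in decane at 150 °C without acid, so the route is rejoined at 13 and then 14.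

Step 16 (ring-closing metathesis). Closure onto the hindered isopropenyl group may be slower than isomerisation of the allylic alcohol to an ethyl ketone, or slower than dimerisation at the vinyl group. The fallback sets out from vinyl ketone 20, which has no carbinol to isomerise and does not homodimerise readily. The same ruthenium catalyst should close it to the decalin enone F3. Reduction with NaBH4 and CeCl3·7H2O from the open face gives the axial 6-epi alcohol F4. Mitsunobu inversion (4-nitrobenzoic acid, PPh3, DIAD) gives the equatorial 4-nitrobenzoate F5, and iBu2AlH cleaves this ester without touching the alkynylsilane, returning to 22.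

Step 18 (hydride opening of the epoxide). Attack at C7 gives a diequatorial rather than a diaxial opening and takes place next to the O6 aluminate. It may therefore be slow, leaving room for base-induced isomerisation of the epoxide to an allylic alcohol. The fallback sets out from 23 and replaces hydride by a softer, stronger nucleophile. Phenylselenide, from PhSeSePh and NaBH4 in EtOH, opens the epoxide at C7 with inversion to give the 7-phenylselanyl 6,8-diol F6. Radical reduction with Bu3SnH and AIBN then removes selenium, returning to 24.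

Further compounds
F1 | step 9 | {(5E)-7-(chloromethoxy)-6-methylhept-5-en-1-yn-1-yl}trimethylsilane | ClCOC/C(C)=C/CCC#C[Si](C)(C)C
F2 | step 9 | ({[(2E)-2-methyl-7-(trimethylsilyl)hept-2-en-6-yn-1-yl]oxy}methyl)triphenylphosphonium chloride | [Cl-].C[Si](C)(C)C#CCC/C=C(\C)COC[P+](c1ccccc1)(c1ccccc1)c1ccccc1
F3 | step 16 | (4S,5S,9R,10S)-18-(tert-butyldiphenylsilyloxy)-14-(trimethylsilyl)-15,16-dinorlabd-7-en-13-yn-6-one | C[Si](C)(C)C#CCC[C@H]1[C@]2(C)CCC[C@](C)(CO[Si](c3ccccc3)(c3ccccc3)C(C)(C)C)[C@H]2C(=O)C=C1C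
F4 | step 16 | 6-epimer of 22 (axial 6S alcohol) | C[Si](C)(C)C#CCC[C@H]1[C@]2(C)CCC[C@](C)(CO[Si](c3ccccc3)(c3ccccc3)C(C)(C)C)[C@H]2[C@@H](O)C=C1C
F5 | step 16 | 4-nitrobenzoate of 22 | C[Si](C)(C)C#CCC[C@H]1[C@]2(C)CCC[C@](C)(CO[Si](c3ccccc3)(c3ccccc3)C(C)(C)C)[C@H]2[C@H](OC(=O)c3ccc(cc3)[N+](=O)[O-])C=C1C
F6 | step 18 | 7-phenylselanyl derivative of 24 (selenium trans to O8) | C[Si](C)(C)C#CCC[C@H]1[C@]2(C)CCC[C@](C)(CO[Si](c3ccccc3)(c3ccccc3)C(C)(C)C)[C@H]2[C@H](O)[C@@H]([Se]c3ccccc3)[C@]1(C)O
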